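**Plan**

1. Cuts: first the interflavan C4(upper)–C8(lower) bond (Friedel–Crafts, flavan-4-yl cation + ring A of the lower unit). Lower ring C (O1–C2–C3–C4–C4a–C8a) is then traced through its C3 ketone to a five-membered 2-aryl-2,3-dihydrobenzofuran-3-ol ring (O1–C2–C3–C3a–C7a) that carries C4 as an exocyclic CH2OMs on C3. That ring is cut at C2–C3 (carbene C–H insertion) to an aryl diazoacetate of the symmetric tris(4-benzyloxybenzyl) ether of phloroacetophenone. The upper C2–aryl bond is cut to 7-benzyloxychromone + an arylboronic acid.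
2. Forward: ring A is bought; C–H insertion closes the five-membered ring; C3 is hydroxylated, its ester reduced and mesylated; a 1,2-shift of the ring A carbon from C3 to the CH2 enlarges the ring to the flavan-3-one; reduction gives the 2,3-cis alcohol; the upper flavan is joined at C8; hydrogenolysis frees all phenols.
3. Feature that makes the key event possible: in lower ring C, C3 bears oxygen and C4 is a CH2 bonded to C4a, the ring A carbon with oxygen on both ortho carbons (C5, C8a) and on the para carbon (C7). Such an aryl carbon migrates very readily and the C3 oxygen supplies the push, so the flavan-3-one is the natural product of a semipinacol shift from the dihydrobenzofuran.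
4. Stereochemistry: lower C2 from Rh2(R-PTAD)4 (C–H insertion); lower C3 relayed from C2 (hydride anti to the aryl group); upper C2 from Pd(OCOCF3)2 with the (R)-tert-butyl pyridine–oxazoline ligand; upper C4 relayed from upper C2 (axial attack on the cation, trans to the aryl group).
5. One 4-benzyloxybenzyl arm becomes C2 and ring B; the other two protect O5 and O7 and fall in the final hydrogenolysis.

Key step: step 8

Assumption: the sense of induction in steps 4 and 11 is taken from the closest simpler substrates (2-benzyloxyphenyl diazoacetates; unsubstituted chromone); should a first run show the opposite sense, the mirror-image catalyst or ligand, both available, is to be used.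

**Route**

Step 1
Reactants: 1 2',4',6'-trihydroxyacetophenone; 2 4-(benzyloxy)benzyl chloride (3.3 equiv in all, three of which are consumed)
Product: 3 1-{2,4,6-tris[(4-benzyloxybenzyl)oxy]phenyl}ethan-1-one
Conditions: K2CO3, KI (cat.), DMF, 70 °C
Reagents that add atoms: 4-(benzyloxy)benzyl chloride (second and third equivalents of 2), ClCc1ccc(OCc2ccccc2)cc1.ClCc1ccc(OCc2ccccc2)cc1
Why: Threefold Williamson ether synthesis in which each of the three phenolic hydroxyls takes up one molecule of 2; the acetyl group lowers the nucleophilicity of the ring carbons so that O-alkylation should prevail over C-alkylation, and warm DMF also alkylates the two hydrogen-bonded ortho hydroxyls.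

Step 2
Reactants: 3 1-{2,4,6-tris[(4-benzyloxybenzyl)oxy]phenyl}ethan-1-one
Product: 5 methyl 2-oxo-2-{2,4,6-tris[(4-benzyloxybenzyl)oxy]phenyl}acetate, via arylglyoxylic acid 4 (not isolated)
Conditions: SeO2, pyridine, 100 °C; filter, evaporate; then MeI, K2CO3, DMF, rt
Reagents that add atoms: selenium dioxide, O=[Se]=O; iodomethane, CI
Why: Riley-type SeO2 oxidation of an aryl methyl ketone in pyridine should stop at the arylglyoxylic acid, which is methylated as its carboxylate in the same flask; the benzylic ethers are inert to both sets of conditions.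

Step 3
Reactants: 5 methyl 2-oxo-2-{2,4,6-tris[(4-benzyloxybenzyl)oxy]phenyl}acetate
Product: 7 methyl 2-diazo-2-{2,4,6-tris[(4-benzyloxybenzyl)oxy]phenyl}acetate, via tosylhydrazone 6 (not isolated)
Conditions: TsNHNH2, toluene, 80 °C; then DBU, CH2Cl2, rt
Reagents that add atoms: p-toluenesulfonohydrazide, Cc1ccc(cc1)S(=O)(=O)NN
Why: Condensation at the ketone of the α-keto ester and base-induced loss of sulfinate (Bamford–Stevens diazo synthesis) is the standard entry from arylglyoxylates to aryldiazoacetates.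

Step 4
Reactants: 7 methyl 2-diazo-2-{2,4,6-tris[(4-benzyloxybenzyl)oxy]phenyl}acetate
Product: 8 methyl (2S,3R)-2-[4-(benzyloxy)phenyl]-4,6-bis{[4-(benzyloxy)benzyl]oxy}-2,3-dihydro-1-benzofuran-3-carboxylate (2,3-cis)
Conditions: Rh2(R-PTAD)4 (dirhodium tetrakis[(R)-N-phthaloyl-(1-adamantyl)glycinate], 1 mol %), toluene, −60 °C, slow addition of 7
Reagents that add atoms: none
Why: Intramolecular 1,5 C–H insertion of the donor/acceptor dirhodium carbene into a benzylic C–H bond α to ether oxygen closes the O1–C2–C3–C3a–C7a ring; the two ortho ether arms are homotopic, so only one constitution can form, and the chiral carboxylate catalyst selects one of the two enantiotopic benzylic hydrogens, which sets C2 as S (and C3 as R, cis, through the concerted insertion).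

Step 5
Reactants: 8 methyl (2S,3R)-2-[4-(benzyloxy)phenyl]-4,6-bis{[4-(benzyloxy)benzyl]oxy}-2,3-dihydro-1-benzofuran-3-carboxylate
Product: 9 methyl (2R,3S)-2-[4-(benzyloxy)phenyl]-4,6-bis{[4-(benzyloxy)benzyl]oxy}-3-hydroxy-2,3-dihydro-1-benzofuran-3-carboxylate (3-OH trans to the 2-aryl group)
Conditions: KN(SiMe3)2, THF, −78 °C; 2-(phenylsulfonyl)-3-phenyloxaziridine; AcOH quench
Reagents that add atoms: 2-(phenylsulfonyl)-3-phenyloxaziridine, O=S(=O)(c1ccccc1)N1OC1c1ccccc1
Why: Enolate hydroxylation with an N-sulfonyloxaziridine; the planar enolate should be attacked on the face away from the C2 aryl group, the C2–O1 bond lies in the nodal plane of the enolate so that β-elimination (and loss of the C2 configuration) is not expected at −78 °C, and the configuration of the new carbinol center is immaterial because step 8 erases it (the descriptor at C2 changes only through priorities).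

Step 6
Reactants: 9 methyl (2R,3S)-2-[4-(benzyloxy)phenyl]-4,6-bis{[4-(benzyloxy)benzyl]oxy}-3-hydroxy-2,3-dihydro-1-benzofuran-3-carboxylate
Product: 10 (2R,3R)-2-[4-(benzyloxy)phenyl]-4,6-bis{[4-(benzyloxy)benzyl]oxy}-3-(hydroxymethyl)-2,3-dihydro-1-benzofuran-3-ol
Conditions: LiAlH4, THF, 0 °C; aq. NaOH work-up
Reagents that add atoms: none
Why: Hydride reduction of the ester to the primary alcohol; the basic work-up keeps the tertiary, ring A-benzylic alcohol from ionizing.

Step 7
Reactants: 10 (2R,3R)-2-[4-(benzyloxy)phenyl]-4,6-bis{[4-(benzyloxy)benzyl]oxy}-3-(hydroxymethyl)-2,3-dihydro-1-benzofuran-3-ol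
Product: 11 {(2R,3R)-2-[4-(benzyloxy)phenyl]-4,6-bis{[4-(benzyloxy)benzyl]oxy}-3-hydroxy-2,3-dihydro-1-benzofuran-3-yl}methyl methanesulfonate
Conditions: MsCl (1.1 equiv), Et3N, CH2Cl2, −40 °C; cold NaHCO3 wash, used crude
Reagents that add atoms: methanesulfonyl chloride, CS(=O)(=O)Cl
Why: Selective sulfonylation of the primary hydroxyl; the tertiary hydroxyl is too hindered to react at −40 °C.

Step 8
Reactants: 11 {(2R,3R)-2-[4-(benzyloxy)phenyl]-4,6-bis{[4-(benzyloxy)benzyl]oxy}-3-hydroxy-2,3-dihydro-1-benzofuran-3-yl}methyl methanesulfonate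
Product: 12 (2R)-2-[4-(benzyloxy)phenyl]-5,7-bis{[4-(benzyloxy)benzyl]oxy}chroman-3-one
Conditions: Al(C2H5)3 (3 equiv), CH2Cl2, −78 to −30 °C
Reagents that add atoms: none
Why: Al(C2H5)3 turns the tertiary C3–OH into an aluminium alkoxide and activates the primary mesylate; the C3a carbon of the 1,3,5-trioxygenated ring A attacks the CH2 carbon from the rear (ipso, 3-exo-tet) to give a spiro[2.5]octadienyl (phenonium) cation, and the alkoxide lone pair at C3 then breaks the C3–C3a bond of this donor–acceptor cyclopropane, so that the aryl carbon ends on the former CH2 (now C4) and C3 becomes the ketone. The closest known reaction types are the organoaluminium-promoted semipinacol rearrangement of β-mesyloxy tertiary alcohols and the Tiffeneau–Demjanov ring expansion of 1-(aminomethyl)benzocycloalkan-1-ols with aryl migration. The six-membered O1–C2–C3–C4–C4a–C8a ring is not closed by a separate ring-forming attack: it arises from the five-membered O1–C2–C3–C3a–C7a ring by the 1,2-shift of the aryl carbon, which inserts the exocyclic CH2 between C3 and the arene. No stereocenter is created; C2 is not involved and should keep its configuration under the cold, aprotic conditions, under which α-aryl ketones are not enolized by this reagent, while the C3 carbinol center is erased. The selectivity needed is migration of the aryl carbon in preference to C2 (which would give the chroman-4-one), to epoxide closure and to ionization of the tertiary benzylic C3–O bond with aromatization to the benzofuran; the two ortho oxygens and the para oxygen make the aryl carbon by far the better migrating group, C2 carries the electron-withdrawing O1, the aluminium alkoxide is too weakly nucleophilic to close the epoxide, and no protic acid is present.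

Step 9
Reactants: 12 (2R)-2-[4-(benzyloxy)phenyl]-5,7-bis{[4-(benzyloxy)benzyl]oxy}chroman-3-one
Product: 13 (2R,3R)-2-[4-(benzyloxy)phenyl]-5,7-bis{[4-(benzyloxy)benzyl]oxy}chroman-3-ol (2,3-cis)
Conditions: LiBH(s-Bu)3, LiBr, THF, −78 °C
Reagents that add atoms: none
Why: Substrate-controlled ketone reduction with a bulky trialkylborohydride; hydride adds to the C3 carbonyl from the face opposite the C2 aryl group, which places the hydroxyl cis to the aryl group (3R), the established outcome for protected flavan-3-ones.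

Step 10
Reactants: 14 7-hydroxy-4H-chromen-4-one
Product: 15 7-(benzyloxy)-4H-chromen-4-one
Conditions: BnBr, K2CO3, DMF, rt
Reagents that add atoms: benzyl bromide, BrCc1ccccc1
Why: Williamson ether synthesis at the only hydroxyl.

Step 11
Reactants: 15 7-(benzyloxy)-4H-chromen-4-one; 16 [4-(benzyloxy)phenyl]boronic acid (2 equiv)
Product: 17 (2S)-7-(benzyloxy)-2-[4-(benzyloxy)phenyl]chroman-4-one
Conditions: Pd(OCOCF3)2 (5 mol %), (R)-4-tert-butyl-2-(pyridin-2-yl)-4,5-dihydrooxazole (6 mol %), NH4PF6, H2O, ClCH2CH2Cl, 60 °C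
Reagents that add atoms: none
Why: Palladium-catalyzed asymmetric conjugate addition of an arylboronic acid to a chromone with a pyridine–oxazoline ligand; the ligand controls the face of aryl-palladium insertion and sets C2 as S, and the neutral medium avoids ring opening of the flavanone to the chalcone.

Step 12
Reactants: 17 (2S)-7-(benzyloxy)-2-[4-(benzyloxy)phenyl]chroman-4-one
Product: 18 (2S,4S)-7-(benzyloxy)-2-[4-(benzyloxy)phenyl]chroman-4-ol (2,4-cis)
Conditions: NaBH4, THF–MeOH, 0 °C
Reagents that add atoms: none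
Why: Borohydride reduction of the chroman-4-one; axial hydride delivery should give the 2,4-cis alcohol, but the C4 configuration is immaterial because this center is ionized in step 13.

Step 13
Reactants: 13 (2R,3R)-2-[4-(benzyloxy)phenyl]-5,7-bis{[4-(benzyloxy)benzyl]oxy}chroman-3-ol (2.5 equiv, excess recovered); 18 (2S,4S)-7-(benzyloxy)-2-[4-(benzyloxy)phenyl]chroman-4-ol
Product: 19 (2R,3R)-8-{(2S,4R)-7-(benzyloxy)-2-[4-(benzyloxy)phenyl]chroman-4-yl}-2-[4-(benzyloxy)phenyl]-5,7-bis{[4-(benzyloxy)benzyl]oxy}chroman-3-ol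
Conditions: BF3·OEt2 (0.3 equiv), 4 Å molecular sieves, CH2Cl2, −78 to −40 °C
Reagents that add atoms: none
Why: Lewis acid-promoted Friedel–Crafts alkylation through the flavan-4-yl cation (stabilized by O1 and the para 7-benzyloxy group), formed from 18 with loss of its C4 hydroxyl as water; ring A of 13 should react at C8, which is flanked by only one benzylic ether arm, not at C6 between two, and the nucleophile adds axially to the half-chair cation with the C2 aryl group equatorial, which gives the 2,4-trans (4R) product.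

Step 14
Reactants: 19 (2R,3R)-8-{(2S,4R)-7-(benzyloxy)-2-[4-(benzyloxy)phenyl]chroman-4-yl}-2-[4-(benzyloxy)phenyl]-5,7-bis{[4-(benzyloxy)benzyl]oxy}chroman-3-ol
Product: 20 (2R,3R)-8-[(2S,4R)-7-hydroxy-2-(4-hydroxyphenyl)chroman-4-yl]-2-(4-hydroxyphenyl)chromane-3,5,7-triol (CNP0254623.2)
Conditions: H2 (1 atm), Pd(OH)2/C, THF–MeOH, rt
Reagents that add atoms: none
Why: Hydrogenolysis of all benzylic C–O ether bonds (each 4-benzyloxybenzyl ether falls to p-cresol and toluene); the flavan C2–O1 bonds and the interflavan C–C bond are not expected to cleave under these conditions and no stereocenter is touched.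

**Compound list**

1 | 2',4',6'-trihydroxyacetophenone | CC(=O)c1c(O)cc(O)cc1O | starting material
2 | 4-(benzyloxy)benzyl chloride | ClCc1ccc(OCc2ccccc2)cc1 | starting material
3 | 1-{2,4,6-tris[(4-benzyloxybenzyl)oxy]phenyl}ethan-1-one | CC(=O)c1c(OCc2ccc(OCc3ccccc3)cc2)cc(OCc2ccc(OCc3ccccc3)cc2)cc1OCc1ccc(OCc2ccccc2)cc1 | intermediate
4 | 2-oxo-2-{2,4,6-tris[(4-benzyloxybenzyl)oxy]phenyl}acetic acid | OC(=O)C(=O)c1c(OCc2ccc(OCc3ccccc3)cc2)cc(OCc2ccc(OCc3ccccc3)cc2)cc1OCc1ccc(OCc2ccccc2)cc1 | intermediate (not isolated)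
5 | methyl 2-oxo-2-{2,4,6-tris[(4-benzyloxybenzyl)oxy]phenyl}acetate | COC(=O)C(=O)c1c(OCc2ccc(OCc3ccccc3)cc2)cc(OCc2ccc(OCc3ccccc3)cc2)cc1OCc1ccc(OCc2ccccc2)cc1 | intermediate
6 | methyl 2-(2-tosylhydrazinylidene)-2-{2,4,6-tris[(4-benzyloxybenzyl)oxy]phenyl}acetate | COC(=O)C(=NNS(=O)(=O)c1ccc(C)cc1)c1c(OCc2ccc(OCc3ccccc3)cc2)cc(OCc2ccc(OCc3ccccc3)cc2)cc1OCc1ccc(OCc2ccccc2)cc1 | intermediate (not isolated)
7 | methyl 2-diazo-2-{2,4,6-tris[(4-benzyloxybenzyl)oxy]phenyl}acetate | COC(=O)C(=[N+]=[N-])c1c(OCc2ccc(OCc3ccccc3)cc2)cc(OCc2ccc(OCc3ccccc3)cc2)cc1OCc1ccc(OCc2ccccc2)cc1 | intermediate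
8 | methyl (2S,3R)-2-[4-(benzyloxy)phenyl]-4,6-bis{[4-(benzyloxy)benzyl]oxy}-2,3-dihydro-1-benzofuran-3-carboxylate | COC(=O)[C@@H]1c2c(OCc3ccc(OCc4ccccc4)cc3)cc(OCc3ccc(OCc4ccccc4)cc3)cc2O[C@@H]1c1ccc(OCc2ccccc2)cc1 | intermediate
9 | methyl (2R,3S)-2-[4-(benzyloxy)phenyl]-4,6-bis{[4-(benzyloxy)benzyl]oxy}-3-hydroxy-2,3-dihydro-1-benzofuran-3-carboxylate | COC(=O)[C@]1(O)c2c(OCc3ccc(OCc4ccccc4)cc3)cc(OCc3ccc(OCc4ccccc4)cc3)cc2O[C@@H]1c1ccc(OCc2ccccc2)cc1 | intermediate
10 | (2R,3R)-2-[4-(benzyloxy)phenyl]-4,6-bis{[4-(benzyloxy)benzyl]oxy}-3-(hydroxymethyl)-2,3-dihydro-1-benzofuran-3-ol | OC[C@]1(O)c2c(OCc3ccc(OCc4ccccc4)cc3)cc(OCc3ccc(OCc4ccccc4)cc3)cc2O[C@@H]1c1ccc(OCc2ccccc2)cc1 | intermediate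
11 | {(2R,3R)-2-[4-(benzyloxy)phenyl]-4,6-bis{[4-(benzyloxy)benzyl]oxy}-3-hydroxy-2,3-dihydro-1-benzofuran-3-yl}methyl methanesulfonate | CS(=O)(=O)OC[C@]1(O)c2c(OCc3ccc(OCc4ccccc4)cc3)cc(OCc3ccc(OCc4ccccc4)cc3)cc2O[C@@H]1c1ccc(OCc2ccccc2)cc1 | intermediate
12 | (2R)-2-[4-(benzyloxy)phenyl]-5,7-bis{[4-(benzyloxy)benzyl]oxy}chroman-3-one | O=C1Cc2c(OCc3ccc(OCc4ccccc4)cc3)cc(OCc3ccc(OCc4ccccc4)cc3)cc2O[C@@H]1c1ccc(OCc2ccccc2)cc1 | intermediate
13 | (2R,3R)-2-[4-(benzyloxy)phenyl]-5,7-bis{[4-(benzyloxy)benzyl]oxy}chroman-3-ol | O[C@@H]1Cc2c(OCc3ccc(OCc4ccccc4)cc3)cc(OCc3ccc(OCc4ccccc4)cc3)cc2O[C@@H]1c1ccc(OCc2ccccc2)cc1 | intermediate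
14 | 7-hydroxy-4H-chromen-4-one | O=c1ccoc2cc(O)ccc12 | starting material
15 | 7-(benzyloxy)-4H-chromen-4-one | O=c1ccoc2cc(OCc3ccccc3)ccc12 | intermediate
16 | [4-(benzyloxy)phenyl]boronic acid | OB(O)c1ccc(OCc2ccccc2)cc1 | starting material
17 | (2S)-7-(benzyloxy)-2-[4-(benzyloxy)phenyl]chroman-4-one | O=C1C[C@@H](c2ccc(OCc3ccccc3)cc2)Oc2cc(OCc3ccccc3)ccc21 | intermediate
18 | (2S,4S)-7-(benzyloxy)-2-[4-(benzyloxy)phenyl]chroman-4-ol | O[C@H]1C[C@@H](c2ccc(OCc3ccccc3)cc2)Oc2cc(OCc3ccccc3)ccc21 | intermediate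
19 | (2R,3R)-8-{(2S,4R)-7-(benzyloxy)-2-[4-(benzyloxy)phenyl]chroman-4-yl}-2-[4-(benzyloxy)phenyl]-5,7-bis{[4-(benzyloxy)benzyl]oxy}chroman-3-ol | c1ccccc1COc1ccc([C@@H]2C[C@@H](c3c(OCc5ccc(OCc6ccccc6)cc5)cc(OCc5ccc(OCc6ccccc6)cc5)c4c3O[C@H](c3ccc(OCc5ccccc5)cc3)[C@H](O)C4)c3ccc(OCc5ccccc5)cc3O2)cc1 | intermediate
20 | (2R,3R)-8-[(2S,4R)-7-hydroxy-2-(4-hydroxyphenyl)chroman-4-yl]-2-(4-hydroxyphenyl)chromane-3,5,7-triol | Oc1ccc([C@@H]2C[C@@H](c3c(O)cc(O)c4c3O[C@H](c3ccc(O)cc3)[C@H](O)C4)c3ccc(O)cc3O2)cc1 | target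

**Totals**

Total step count: 14. Longest linear sequence: 11 steps (steps 1–9, 13, 14).

**Steps most likely to fail**

1. Step 8 (ring expansion). What may go wrong: ionization of the tertiary C3–O bond with loss of the C2 proton and aromatization to the benzofuran; closure of the alkoxide onto the CH2 to a spiro-epoxide; enolization of the product with erosion of the C2 configuration. Fallback: a Tiffeneau–Demjanov ring expansion, which replaces sulfonate and Lewis acid by a diazonium leaving group. It sets out from hydroxy ester 9: ammonolysis (NH3, MeOH, 60 °C) should give the primary amide F1, LiAlH4 (THF, reflux) the amino alcohol F2, and NaNO2 in aqueous AcOH–THF at 0 °C the diazonium ion, from which dinitrogen leaves with the same shift of the ring A carbon. The fallback comes back to the route at ketone 12.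

2. Step 13 (interflavan coupling). What may go wrong: poor facial selectivity at C4 of the cation, competing attack at C6, self-condensation of the cation precursor, and acid cleavage of the 4-benzyloxybenzyl ethers. Fallback: a change of electrophile and of the mode of activation, from hard-acid ionization of the alcohol to thiophilic activation of a thioether under non-protic conditions. It sets out from 18: BnSH with ZnI2 in CH2Cl2 should give the 4-benzylsulfanylflavan F3 (both C4 epimers serve); AgBF4 in THF at 0 °C, with slow addition to excess 13, releases the same cation without Brønsted or boron Lewis acid. The fallback comes back at 19.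

3. Step 4 (C–H insertion). What may go wrong: poor enantiofacial discrimination because the 2,6-dialkoxyaryl group is twisted out of the carbene plane, and carbene dimerization.

**Further compounds**

F1 | step 8 | (2R,3S)-2-[4-(benzyloxy)phenyl]-4,6-bis{[4-(benzyloxy)benzyl]oxy}-3-hydroxy-2,3-dihydro-1-benzofuran-3-carboxamide | NC(=O)[C@]1(O)c2c(OCc3ccc(OCc4ccccc4)cc3)cc(OCc3ccc(OCc4ccccc4)cc3)cc2O[C@@H]1c1ccc(OCc2ccccc2)cc1
F2 | step 8 | (2R,3R)-3-(aminomethyl)-2-[4-(benzyloxy)phenyl]-4,6-bis{[4-(benzyloxy)benzyl]oxy}-2,3-dihydro-1-benzofuran-3-ol | NC[C@]1(O)c2c(OCc3ccc(OCc4ccccc4)cc3)cc(OCc3ccc(OCc4ccccc4)cc3)cc2O[C@@H]1c1ccc(OCc2ccccc2)cc1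
F3 | step 13 | (2S)-4-(benzylsulfanyl)-7-(benzyloxy)-2-[4-(benzyloxy)phenyl]chromane (C4 epimers) | C(c1ccccc1)SC1C[C@@H](c2ccc(OCc3ccccc3)cc2)Oc2cc(OCc3ccccc3)ccc21
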